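## Retrosynthetic overview
1. Kuwanon A is the tris-MOM-protected 3-prenylflavone, after final acidolysis. Its 2,2-dimethylchromene is formed last from a free 2'-OH by propargylation and aromatic Claisen/oxa-6π closure onto the only free ortho carbon (C3'). The prenyl-bearing chromone has to be built first because an electron-rich chromene would not survive ICl or Ni(0).
2. The C3-prenyl group comes from a 3-iodoflavone by a proposed Ni-catalysed, linear-selective reductive cross-coupling with prenyl acetate (the new step).
3. The 3-iodoflavone comes from 6-endo iodocyclisation of an o-(MOM-oxy)aryl ynone. The ynone comes from oxidation of the propargylic alcohol formed from a lithium aryl acetylide and tris-MOM-phloroglucinaldehyde.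
4. The acetylide comes from 2,4-dihydroxybenzaldehyde (4-O-MOM, 2-O-TIPS, Ohira–Bestmann). Rings are formed in the order: pyranone (C ring), then C3-prenyl, then the dimethylpyran (chromene).

Assumptions:
- Kuwanon A as drawn has no stereocentres, because the CMe2 carbon carries two identical methyls. No enantio-control is needed, and the "single enantiomer" is the achiral compound.
- MOMCl/DIPEA alkylates the 4-OH of 2,4-dihydroxybenzaldehyde selectively, because the 2-OH is hydrogen-bonded to the aldehyde.

## Route

**Step 1**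
Reactants: 1 (2,4-dihydroxybenzaldehyde)
Product: 2 (2-hydroxy-4-(methoxymethoxy)benzaldehyde)
Conditions: MOMCl (1.05 equiv), i-Pr2NEt, CH2Cl2, 0 °C
Reagents that add atoms: MOMCl, ClCOC
Why: The more acidic, non-chelated 4-OH is alkylated selectively (Williamson-type O-alkylation), leaving the H-bonded 2-OH free.

**Step 2**
Reactants: 2
Product: 3 (2-(triisopropylsilyloxy)-4-(methoxymethoxy)benzaldehyde)
Conditions: TIPSCl, imidazole, DMF, rt
Reagents that add atoms: TIPSCl, CC(C)[Si](Cl)(C(C)C)C(C)C
Why: Silyl protection of the 2-OH gives a group that is orthogonal to MOM and is removed later by fluoride. TIPS is chosen over TBS for stability to K2CO3/MeOH in step 3.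

**Step 3**
Reactants: 3
Product: 4 (1-ethynyl-4-(methoxymethoxy)-2-(TIPS-oxy)benzene)
Conditions: Bestmann–Ohira reagent (1.5 equiv), K2CO3, MeOH, 0 °C to rt
Reagents that add atoms: dimethyl (1-diazo-2-oxopropyl)phosphonate, CC(=O)C(=[N+]=[N-])P(=O)(OC)OC (supplies the new alkyne carbon)
Why: Seyferth–Gilbert homologation under Ohira–Bestmann conditions converts the aryl aldehyde to the terminal alkyne without strong base.

**Step 4**
Reactants: 5 (2,4,6-trihydroxybenzaldehyde)
Product: 6 (2,4,6-tris(methoxymethoxy)benzaldehyde)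
Conditions: NaH (3.6 equiv), MOMCl (3.6 equiv), THF/DMF, 0 °C to rt
Reagents that add atoms: MOMCl, ClCOC
Why: Exhaustive Williamson-type MOM protection gives a symmetric aldehyde in which either ortho OMOM can later become the ring oxygen.

**Step 5**
Reactants: 4 and 6
Product: 7 (1-[2,4,6-tris(MOM-oxy)phenyl]-3-[4-MOM-oxy-2-(TIPS-oxy)phenyl]prop-2-yn-1-ol)
Conditions: 4 + n-BuLi (1.05 equiv), THF, −78 °C, 30 min; then 6, −78 to 0 °C
Reagents that add atoms: none (n-BuLi is removed on work-up)
Why: Nucleophilic 1,2-addition of a lithium acetylide to the aldehyde, assisted by chelation to the ortho MOM oxygens, forms the C–C bond.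

**Step 6**
Reactants: 7
Product: 8 (ynone: 1-[2,4,6-tris(MOM-oxy)phenyl]-3-[4-MOM-oxy-2-(TIPS-oxy)phenyl]prop-2-yn-1-one)
Conditions: Dess–Martin periodinane (1.3 equiv), NaHCO3, CH2Cl2, 0 °C to rt
Reagents that add atoms: none
Why: Dess–Martin oxidation of the propargylic alcohol is mild and leaves the acetals and the silyl ether untouched.

**Step 7**
Reactants: 8
Product: 9 (3-iodo-5,7-bis(MOM-oxy)-2-[4-MOM-oxy-2-(TIPS-oxy)phenyl]-4H-chromen-4-one)
Conditions: ICl (1.2 equiv), NaHCO3 (solid), CH2Cl2, −20 to 0 °C
Reagents that add atoms: ICl, ClI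
Why: Larock-type electrophilic 6-endo-dig iodocyclisation closes the pyranone ring, and the oxonium loses MOM⁺ (trapped as MOMCl) to give the chromone. No chromene or prenyl alkene is present yet to compete for I⁺.

**Step 8**
Reactants: 9 and 10 (prenyl acetate, 3-methylbut-2-en-1-yl acetate)
Product: 11 (3-prenyl-5,7-bis(MOM-oxy)-2-[4-MOM-oxy-2-(TIPS-oxy)phenyl]chromen-4-one)
Conditions: 10 (2 equiv), NiBr2·diglyme (10 mol %), 4,4'-di-tert-butyl-2,2'-bipyridine (12 mol %), Zn dust (3 equiv), TBAI (0.5 equiv), DMA, 40 °C
Reagents that add atoms: prenyl acetate, CC(C)=CCOC(C)=O (supplies the prenyl group)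
Why: Proposed new method: Ni(0)/bipyridine adds oxidatively into the vinylic C–I bond of the α-iodoenone. Zn-generated low-valent Ni ionises prenyl acetate to a π-prenyl-Ni species. C(sp2)–C(sp3) reductive elimination occurs at the unhindered CH2 terminus, because the CMe2 terminus is blocked by the gem-dimethyl group and the tetrasubstituted vinyl-Ni. This gives the linear prenyl (not reverse-prenyl) at C3. The closest known reaction is Ni-catalysed reductive (cross-electrophile) allylation of aryl halides with allylic acetates. It has not been shown on hindered 2-aryl-3-iodochromones or with linear-selective prenylation to make C3-prenylflavones, and it forms the key C3–C(prenyl) bond.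

**Step 9**
Reactants: 11
Product: 12 (3-prenyl-5,7-bis(MOM-oxy)-2-[2-hydroxy-4-MOM-oxyphenyl]chromen-4-one)
Conditions: TBAF (1.1 equiv), AcOH (1.1 equiv), THF, 0 °C, 30 min
Reagents that add atoms: none
Why: Fluoride-mediated desilylation frees only the 2'-OH, and the AcOH buffer protects the chromone and the MOM groups from basic fluoride.

**Step 10**
Reactants: 12 and 13 (3-chloro-3-methylbut-1-yne)
Product: 14 (2'-O-(2-methylbut-3-yn-2-yl) ether of 12)
Conditions: 13 (3 equiv), CuI (10 mol %), DBU (3 equiv), MeCN, 0 °C to rt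
Reagents that add atoms: 3-chloro-3-methylbut-1-yne, CC(C)(Cl)C#C (supplies the CMe2C≡CH unit)
Why: Cu-acetylide-mediated O-propargylation of the phenol by a tertiary propargylic chloride (Godfrey-type) gives the aryl 1,1-dimethylpropargyl ether.

**Step 11**
Reactants: 14
Product: 15 (tris-MOM-protected Kuwanon A)
Conditions: N,N-diethylaniline, 190 °C, sealed tube, 1–2 h
Reagents that add atoms: none (isomerisation)
Why: Aromatic propargyl Claisen [3,3] onto C3' (the only free ortho position, since C1' is substituted) gives an allenyl dienone. Tautomerisation to the allenylphenol, 1,5-H shift to the o-quinone methide, and oxa-6π-electrocyclisation give the 2,2-dimethyl-2H-chromene.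

**Step 12**
Reactants: 15
Product: 16 (Kuwanon A)
Conditions: 3 M aq. HCl, THF/MeOH 1:1, 45 °C, 4 h
Reagents that add atoms: none
Why: Acid-catalysed acetal hydrolysis (MOM removal) liberates the 5-, 7- and 4'-OH groups. The chromene and prenyl alkenes survive the mild, brief acid treatment, and the product is achiral.

## Compound list
1 | 2,4-dihydroxybenzaldehyde | O=Cc1ccc(O)cc1O | starting material
2 | 2-hydroxy-4-(methoxymethoxy)benzaldehyde | O=Cc1ccc(OCOC)cc1O | intermediate
3 | 4-(MOM-oxy)-2-(TIPS-oxy)benzaldehyde | O=Cc1ccc(OCOC)cc1O[Si](C(C)C)(C(C)C)C(C)C | intermediate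
4 | 1-ethynyl-4-(MOM-oxy)-2-(TIPS-oxy)benzene | C#Cc1ccc(OCOC)cc1O[Si](C(C)C)(C(C)C)C(C)C | intermediate
5 | 2,4,6-trihydroxybenzaldehyde | O=Cc1c(O)cc(O)cc1O | starting material
6 | 2,4,6-tris(MOM-oxy)benzaldehyde | O=Cc1c(OCOC)cc(OCOC)cc1OCOC | intermediate
7 | propargylic alcohol from 4 + 6 | OC(C#Cc1ccc(OCOC)cc1O[Si](C(C)C)(C(C)C)C(C)C)c1c(OCOC)cc(OCOC)cc1OCOC | intermediate
8 | ynone | O=C(C#Cc1ccc(OCOC)cc1O[Si](C(C)C)(C(C)C)C(C)C)c1c(OCOC)cc(OCOC)cc1OCOC | intermediate
9 | 3-iodoflavone (5,7,4'-tri-OMOM, 2'-OTIPS) | O=c1c(I)c(-c2ccc(OCOC)cc2O[Si](C(C)C)(C(C)C)C(C)C)oc2cc(OCOC)cc(OCOC)c12 | intermediate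
10 | prenyl acetate | CC(C)=CCOC(C)=O | starting material
11 | 3-prenylflavone (2'-OTIPS, tri-OMOM) | O=c1c(CC=C(C)C)c(-c2ccc(OCOC)cc2O[Si](C(C)C)(C(C)C)C(C)C)oc2cc(OCOC)cc(OCOC)c12 | intermediate
12 | 3-prenyl-2'-hydroxyflavone (tri-OMOM) | O=c1c(CC=C(C)C)c(-c2ccc(OCOC)cc2O)oc2cc(OCOC)cc(OCOC)c12 | intermediate
13 | 3-chloro-3-methylbut-1-yne | CC(C)(Cl)C#C | starting material
14 | 2'-O-(1,1-dimethylpropargyl) ether | O=c1c(CC=C(C)C)c(-c2ccc(OCOC)cc2OC(C)(C)C#C)oc2cc(OCOC)cc(OCOC)c12 | intermediate
15 | tris-MOM Kuwanon A | O=c1c(CC=C(C)C)c(-c2ccc(OCOC)c3c2OC(C)(C)C=C3)oc2cc(OCOC)cc(OCOC)c12 | intermediate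
16 | Kuwanon A (achiral) | CC(C)=CCc1c(-c2ccc(O)c3c2OC(C)(C)C=C3)oc2cc(O)cc(O)c2c1=O | target

**Total steps:** 12 (11 for the B-ring chain plus 1 for the A-ring aldehyde, with the two chains meeting at step 5).
**Longest linear sequence:** 11 steps (1 → 2 → 3 → 4 → 7 → 8 → 9 → 11 → 12 → 14 → 15 → 16).

## Three steps most likely to fail
1. **Step 8 (proposed new Ni prenylation).** Likely problems are protodeiodination of the hindered 3-iodoflavone, branched (reverse-prenyl) product, or Ni ionisation of the allylic ether bond in the chromene.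
   Fallback (known chemistry): Stille coupling of 9 with allyl-SnBu3 (Pd(PPh3)4, DMF), then cross-metathesis with 2-methylbut-2-ene (Grubbs–Hoveyda II) to convert the 3-allyl group into 3-prenyl (11).
2. **Step 11 (propargyl Claisen at 190 °C).** Likely problems are thermal decomposition, or ortho–ortho rearrangement toward the substituted C1' position.
   Fallback: skip steps 10–11 and treat phenol 12 with PhB(OH)2, EtCO2H and 3-methylbut-2-enal in toluene at 110 °C (boronate-templated o-quinone methide/oxa-6π annulation) to give 15 directly.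
3. **Step 12 (global MOM removal).** Likely problems are incomplete cleavage of the 5-OMOM group next to the carbonyl, or acid-induced damage to the chromene or prenyl alkenes.
   Fallback: convert the MOM ethers to acetates (Ac2O, ZnCl2, CH2Cl2), then cleave the acetates with K2CO3/MeOH at 0 °C. This replaces aqueous acidolysis with Lewis-acid acetolysis followed by mild base methanolysis.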